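**Plan**

- Retrosynthesis: the two aryl silyl ethers and the C5'–prenyl bond (held as a C5' bromide) are cut first, then the C4–C4a aryl ketone bond of ring C, then the O1–C2 ether bond, the C2–C3 bond (a formaldehyde unit) and last the C3–C4 homologation of a ring B benzaldehyde.
- Forward: ring B aldehyde → arylacetic acid (C3, C4) → N-acyl oxazolidinone → hydroxymethylation (C2) → Mitsunobu ether with the ring A phenol (O1) → free acid → closure of ring C → prenylation → desilylation. Rings A and B are bought; ring C is the only ring made.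
- Enabling feature: C4a of ring A is ortho to O1 and para to the C7 oxygen, so the carbon that must receive the C4 acyl group is the most nucleophilic site of a resorcinol diether that already carries the O1–C2–C3 chain. Ring C closes there by intramolecular acylation.
- Stereochemistry: C3 (S) is set by (R)-4-benzyloxazolidin-2-one in a titanium enolate hydroxymethylation and carried through as the carboxylic acid. Every step after ring closure avoids base.

Key step: step 10

Remark: the enol ether made in step 2 is used as an E/Z mixture, since both isomers hydrolyse to the same aldehyde; TIPS stands for triisopropylsilyl.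

**Route**

Step 1
Reactants: 1 5-bromo-2-hydroxy-4-methoxybenzaldehyde
Product: 2 5-bromo-4-methoxy-2-(triisopropylsilyloxy)benzaldehyde
Conditions: TIPSCl, imidazole, DMF, rt
Reagents that add atoms: triisopropylsilyl chloride, CC(C)[Si](Cl)(C(C)C)C(C)C
Why: Imidazole-promoted O-silylation of the phenol should give a bulky aryl silyl ether that survives the ylide, Lewis acid and hydroperoxide steps and later keeps this oxygen from attacking the acylium ion.

Step 2
Reactants: 2 5-bromo-4-methoxy-2-(triisopropylsilyloxy)benzaldehyde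
Product: 3 [4-bromo-5-methoxy-2-(2-methoxyethenyl)phenoxy]triisopropylsilane (E/Z mixture)
Conditions: Ph3P(CH2OMe)Cl, KN(SiMe3)2, THF, 0 °C; then 2, 0 °C → rt
Reagents that add atoms: (methoxymethyl)triphenylphosphonium chloride, COC[P+](c1ccccc1)(c1ccccc1)c1ccccc1.[Cl-]
Why: Wittig methoxymethylenation of the aldehyde adds the carbon that becomes C4, and the alkene geometry is of no consequence.

Step 3
Reactants: 3 [4-bromo-5-methoxy-2-(2-methoxyethenyl)phenoxy]triisopropylsilane
Product: 4 2-[5-bromo-4-methoxy-2-(triisopropylsilyloxy)phenyl]acetaldehyde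
Conditions: 2 M aq. HCl, THF, 40 °C; crude aldehyde used at once
Reagents that add atoms: water, O
Why: Acid-catalysed enol ether hydrolysis (protonation at the benzylic carbon, hydration of the oxocarbenium ion, loss of methanol) should free the aldehyde while the aryl silyl ether, far more stable to acid than to base, stays on.

Step 4
Reactants: 4 2-[5-bromo-4-methoxy-2-(triisopropylsilyloxy)phenyl]acetaldehyde
Product: 5 2-[5-bromo-4-methoxy-2-(triisopropylsilyloxy)phenyl]acetic acid
Conditions: NaClO2, NaH2PO4, 2-methyl-2-butene, t-BuOH/H2O, 0 °C → rt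
Reagents that add atoms: NaClO2, [Na+].[O-]Cl=O
Why: Pinnick oxidation converts the enolisable aldehyde into the acid under weakly acidic conditions, the alkene scavenger removing hypochlorous acid before it can chlorinate the electron-rich ring.

Step 5
Reactants: 5 2-[5-bromo-4-methoxy-2-(triisopropylsilyloxy)phenyl]acetic acid; 6 (R)-4-benzyl-1,3-oxazolidin-2-one
Product: 8 (4R)-4-benzyl-3-{[5-bromo-4-methoxy-2-(triisopropylsilyloxy)phenyl]acetyl}-1,3-oxazolidin-2-one, via mixed pivalic anhydride 7 (not isolated)
Conditions: PivCl, Et3N, THF, −20 °C; then LiCl, 6, −20 °C → rt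
Reagents that add atoms: none
Why: N-acylation of the oxazolidinone through the mixed anhydride should occur at the unhindered arylacetyl carbonyl under mild LiCl/Et3N activation.

Step 6
Reactants: 8 (4R)-4-benzyl-3-{[5-bromo-4-methoxy-2-(triisopropylsilyloxy)phenyl]acetyl}-1,3-oxazolidin-2-one
Product: 10 (4R)-4-benzyl-3-[(2S)-2-[5-bromo-4-methoxy-2-(triisopropylsilyloxy)phenyl]-3-hydroxypropanoyl]-1,3-oxazolidin-2-one, via trichlorotitanium enolate 9 (not isolated)
Conditions: TiCl4, i-Pr2NEt, CH2Cl2, 0 °C; then 1,3,5-trioxane, TiCl4, 0 °C; aq. NH4Cl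
Reagents that add atoms: 1,3,5-trioxane, C1OCOCO1
Why: Soft enolisation gives the chelated Z-enolate, and TiCl4-activated formaldehyde should add to the face opposite the C4 benzyl group (auxiliary-controlled aldol-type hydroxymethylation), which sets the future C3 as S; a minor diastereomer would be separable at this stage.

Step 7
Reactants: 11 resorcinol
Product: 12 3-(triisopropylsilyloxy)phenol
Conditions: TIPSCl (1 equiv), imidazole, resorcinol (3 equiv), DMF, 0 °C → rt
Reagents that add atoms: triisopropylsilyl chloride, CC(C)[Si](Cl)(C(C)C)C(C)C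
Why: Statistical monosilylation of the diol used in excess should favour the mono ether, the unreacted resorcinol being washed out with water.

Step 8
Reactants: 10 (4R)-4-benzyl-3-[(2S)-2-[5-bromo-4-methoxy-2-(triisopropylsilyloxy)phenyl]-3-hydroxypropanoyl]-1,3-oxazolidin-2-one; 12 3-(triisopropylsilyloxy)phenol
Product: 13 (4R)-4-benzyl-3-[(2S)-2-[5-bromo-4-methoxy-2-(triisopropylsilyloxy)phenyl]-3-[3-(triisopropylsilyloxy)phenoxy]propanoyl]-1,3-oxazolidin-2-one
Conditions: PPh3, DIAD, THF, 0 °C → rt
Reagents that add atoms: none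
Why: Mitsunobu etherification displaces the alkoxyphosphonium ion of the primary alcohol by the phenoxide in an SN2 reaction at CH2, so the neighbouring stereocentre is untouched, and A(1,3) strain in the imide holds the α-hydrogen in the carbonyl plane and should slow β-elimination.

Step 9
Reactants: 13 (4R)-4-benzyl-3-[(2S)-2-[5-bromo-4-methoxy-2-(triisopropylsilyloxy)phenyl]-3-[3-(triisopropylsilyloxy)phenoxy]propanoyl]-1,3-oxazolidin-2-one
Product: 15 (2S)-2-[5-bromo-4-methoxy-2-(triisopropylsilyloxy)phenyl]-3-[3-(triisopropylsilyloxy)phenoxy]propanoic acid, via peroxy acid 14 (not isolated)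
Conditions: LiOH·H2O, 30% H2O2, THF/H2O (3:1), 0 °C; then aq. Na2SO3; 1 M HCl to pH 3
Reagents that add atoms: hydrogen peroxide, OO
Why: The hydroperoxide anion, more nucleophilic and much less basic than hydroxide, should cleave the exocyclic imide carbonyl at 0 °C without α-epimerisation or loss of the β-aryloxide, and sulfite reduces the peracid to the acid.

Step 10
Reactants: 15 (2S)-2-[5-bromo-4-methoxy-2-(triisopropylsilyloxy)phenyl]-3-[3-(triisopropylsilyloxy)phenoxy]propanoic acid
Product: 17 (3S)-3-[5-bromo-4-methoxy-2-(triisopropylsilyloxy)phenyl]-7-(triisopropylsilyloxy)-2,3-dihydro-4H-chromen-4-one, via acid chloride 16 (not isolated)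
Conditions: (COCl)2, DMF (cat.), CH2Cl2, 0 °C → rt, then evaporation; SnCl4 (1.5 equiv), CH2Cl2, −78 °C; quench into ice-cold dilute HCl
Reagents that add atoms: none
Why: Oxalyl chloride with catalytic DMF makes acid chloride 16 without base, and SnCl4 ionises it to an acylium ion (RCO+ SnCl5−) that attacks ring A at the carbon ortho to O1 and para to the 7-silyloxy group; proton loss from the arenium ion then gives the C4–C4a bond. The closest known reaction type is the intramolecular Friedel–Crafts acylation of 3-aryloxypropanoic acids to chroman-4-ones. Ring C closes as a six-membered ring by attack of the arene on the digonal acylium carbon (6-exo-dig with respect to the C≡O unit), closure onto ring B being geometrically impossible. No stereocentre is formed: C3 comes from acid 15, and its retention rests on the absence of base (no ketene from the α-aryl acid chloride), on fast intramolecular capture at −78 °C and on a cold, non-basic quench before the tin-bound ketone can enolise. The selectivity needed is acylation para and not ortho to the silyloxy group; it is secured because the other site ortho to O1 lies between the two oxygens and is shielded by the triisopropylsilyl group, whose bulk should likewise keep the 2'-silyloxy oxygen from trapping the acylium ion as a benzofuranone.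

Step 11
Reactants: 17 (3S)-3-[5-bromo-4-methoxy-2-(triisopropylsilyloxy)phenyl]-7-(triisopropylsilyloxy)-2,3-dihydro-4H-chromen-4-one; 18 tributyl(3-methylbut-2-en-1-yl)stannane
Product: 19 (3S)-3-[4-methoxy-5-(3-methylbut-2-en-1-yl)-2-(triisopropylsilyloxy)phenyl]-7-(triisopropylsilyloxy)-2,3-dihydro-4H-chromen-4-one
Conditions: Pd(PPh3)4 (10 mol %), toluene, 90 °C, degassed
Reagents that add atoms: none
Why: Kosugi–Migita–Stille coupling (oxidative addition of the aryl bromide to zerovalent palladium, transmetalation from tin, reductive elimination at the unsubstituted allyl terminus) should give the linear prenyl arene with no base present that could enolise the ketone at C3.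

Step 12
Reactants: 19 (3S)-3-[4-methoxy-5-(3-methylbut-2-en-1-yl)-2-(triisopropylsilyloxy)phenyl]-7-(triisopropylsilyloxy)-2,3-dihydro-4H-chromen-4-one
Product: 20 (3S)-7-hydroxy-3-[2-hydroxy-4-methoxy-5-(3-methylbut-2-en-1-yl)phenyl]-2,3-dihydro-4H-chromen-4-one (CNP0227207.1)
Conditions: Bu4NF/AcOH (1:1.2), THF, 0 °C
Reagents that add atoms: none
Why: Fluoride attack at silicon should release both phenols, the acetic acid buffer protonating each phenoxide at once so that the medium stays too weakly basic to enolise the α-aryl ketone, and the prenyl alkene is inert.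

**Compound list**

1 | 5-bromo-2-hydroxy-4-methoxybenzaldehyde | COc1cc(O)c(C=O)cc1Br | starting material
2 | 5-bromo-4-methoxy-2-(triisopropylsilyloxy)benzaldehyde | COc1cc(O[Si](C(C)C)(C(C)C)C(C)C)c(C=O)cc1Br | intermediate
3 | [4-bromo-5-methoxy-2-(2-methoxyethenyl)phenoxy]triisopropylsilane (E/Z mixture) | COC=Cc1cc(Br)c(OC)cc1O[Si](C(C)C)(C(C)C)C(C)C | intermediate
4 | 2-[5-bromo-4-methoxy-2-(triisopropylsilyloxy)phenyl]acetaldehyde | COc1cc(O[Si](C(C)C)(C(C)C)C(C)C)c(CC=O)cc1Br | intermediate
5 | 2-[5-bromo-4-methoxy-2-(triisopropylsilyloxy)phenyl]acetic acid | COc1cc(O[Si](C(C)C)(C(C)C)C(C)C)c(CC(=O)O)cc1Br | intermediate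
6 | (R)-4-benzyl-1,3-oxazolidin-2-one | O=C1N[C@H](Cc2ccccc2)CO1 | starting material
7 | mixed anhydride of acid 5 and pivalic acid (not isolated) | COc1cc(O[Si](C(C)C)(C(C)C)C(C)C)c(CC(=O)OC(=O)C(C)(C)C)cc1Br | intermediate
8 | (4R)-4-benzyl-3-{[5-bromo-4-methoxy-2-(triisopropylsilyloxy)phenyl]acetyl}-1,3-oxazolidin-2-one | COc1cc(O[Si](C(C)C)(C(C)C)C(C)C)c(CC(=O)N2[C@H](Cc3ccccc3)COC2=O)cc1Br | intermediate
9 | trichlorotitanium (Z)-enolate of imide 8 (not isolated) | COc1cc(O[Si](C(C)C)(C(C)C)C(C)C)c(/C=C(\O[Ti](Cl)(Cl)Cl)N2[C@H](Cc3ccccc3)COC2=O)cc1Br | intermediate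
10 | (4R)-4-benzyl-3-[(2S)-2-[5-bromo-4-methoxy-2-(triisopropylsilyloxy)phenyl]-3-hydroxypropanoyl]-1,3-oxazolidin-2-one | COc1cc(O[Si](C(C)C)(C(C)C)C(C)C)c([C@@H](CO)C(=O)N2[C@H](Cc3ccccc3)COC2=O)cc1Br | intermediate
11 | resorcinol | Oc1cccc(O)c1 | starting material
12 | 3-(triisopropylsilyloxy)phenol | Oc1cccc(O[Si](C(C)C)(C(C)C)C(C)C)c1 | intermediate
13 | (4R)-4-benzyl-3-[(2S)-2-[5-bromo-4-methoxy-2-(triisopropylsilyloxy)phenyl]-3-[3-(triisopropylsilyloxy)phenoxy]propanoyl]-1,3-oxazolidin-2-one | COc1cc(O[Si](C(C)C)(C(C)C)C(C)C)c([C@@H](COc2cccc(O[Si](C(C)C)(C(C)C)C(C)C)c2)C(=O)N3[C@H](Cc4ccccc4)COC3=O)cc1Br | intermediate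
14 | (2S)-2-[5-bromo-4-methoxy-2-(triisopropylsilyloxy)phenyl]-3-[3-(triisopropylsilyloxy)phenoxy]propaneperoxoic acid (not isolated) | COc1cc(O[Si](C(C)C)(C(C)C)C(C)C)c([C@@H](COc2cccc(O[Si](C(C)C)(C(C)C)C(C)C)c2)C(=O)OO)cc1Br | intermediate
15 | (2S)-2-[5-bromo-4-methoxy-2-(triisopropylsilyloxy)phenyl]-3-[3-(triisopropylsilyloxy)phenoxy]propanoic acid | COc1cc(O[Si](C(C)C)(C(C)C)C(C)C)c([C@@H](COc2cccc(O[Si](C(C)C)(C(C)C)C(C)C)c2)C(=O)O)cc1Br | intermediate
16 | (2S)-2-[5-bromo-4-methoxy-2-(triisopropylsilyloxy)phenyl]-3-[3-(triisopropylsilyloxy)phenoxy]propanoyl chloride (not isolated) | COc1cc(O[Si](C(C)C)(C(C)C)C(C)C)c([C@@H](COc2cccc(O[Si](C(C)C)(C(C)C)C(C)C)c2)C(=O)Cl)cc1Br | intermediate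
17 | (3S)-3-[5-bromo-4-methoxy-2-(triisopropylsilyloxy)phenyl]-7-(triisopropylsilyloxy)-2,3-dihydro-4H-chromen-4-one | COc1cc(O[Si](C(C)C)(C(C)C)C(C)C)c([C@H]2COc3cc(O[Si](C(C)C)(C(C)C)C(C)C)ccc3C2=O)cc1Br | intermediate
18 | tributyl(3-methylbut-2-en-1-yl)stannane | CCCC[Sn](CCCC)(CCCC)CC=C(C)C | starting material
19 | (3S)-3-[4-methoxy-5-(3-methylbut-2-en-1-yl)-2-(triisopropylsilyloxy)phenyl]-7-(triisopropylsilyloxy)-2,3-dihydro-4H-chromen-4-one | COc1cc(O[Si](C(C)C)(C(C)C)C(C)C)c([C@H]2COc3cc(O[Si](C(C)C)(C(C)C)C(C)C)ccc3C2=O)cc1CC=C(C)C | intermediate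
20 | (3S)-7-hydroxy-3-[2-hydroxy-4-methoxy-5-(3-methylbut-2-en-1-yl)phenyl]-2,3-dihydro-4H-chromen-4-one | COc1cc(O)c([C@H]2COc3cc(O)ccc3C2=O)cc1CC=C(C)C | target

Total step count: 12. Longest linear sequence: 11 steps (1 → 20 through steps 1–6 and 8–12).

**Steps most likely to fail**

1. Step 10. The danger is erosion of the C3 configuration while the acyl group is activated and after the ring has closed (ketene formation from the α-aryl acid chloride, enolisation of the tin-bound ketone), together with diversion of the acylium ion onto the 2'-silyloxy oxygen. The fallback no longer carries the stereocentre through the ring closure but resets it afterwards by dynamic kinetic resolution. It sets out from ketone 17 of whatever enantiomeric purity the cyclisation delivers, so that acid 15 may then be cyclised with more forcing activation such as trifluoroacetic anhydride. Asymmetric transfer hydrogenation with RuCl(p-cymene)[(S,S)-TsDPEN] in HCO2H/Et3N at rt should fix C4 as S, as it does for chroman-4-one. Et3N equilibrates the two enantiomers of the ketone through the enol, and hydride delivery anti to the C3 aryl group selects the (3S) ketone. The product should be the cis alcohol (3S,4S)-3-[5-bromo-4-methoxy-2-(triisopropylsilyloxy)phenyl]-7-(triisopropylsilyloxy)-3,4-dihydro-2H-chromen-4-ol F1. Base-free oxidation of C4 with Dess–Martin periodinane in CH2Cl2 at 0 °C comes back to 17, and the route goes on with step 11.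

2. Step 11. The coupling may go through the γ-carbon of the prenyl group to give the 1,1-dimethylallyl isomer. Oxidative addition of the electron-rich, ortho-substituted bromide may also be slow enough that prolonged heating leads to protodebromination or enolisation at C3. The fallback divides the task into a coupling without regiochemical choice and a neutral chain extension. It sets out from 17: coupling with allyltributylstannane (Bu3SnCH2CH=CH2) under the same Pd(PPh3)4 conditions should give (3S)-3-[4-methoxy-5-(prop-2-en-1-yl)-2-(triisopropylsilyloxy)phenyl]-7-(triisopropylsilyloxy)-2,3-dihydro-4H-chromen-4-one F2. Cross-metathesis of F2 with an excess of 2-methyl-2-butene (second-generation Grubbs catalyst, RuCl2(=CHPh)(H2IMes)(PCy3), CH2Cl2, rt) then comes back to 19.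

3. Step 8. The activated alcohol may undergo β-elimination through the imide enolate to the 2-arylacryloyl imide, and the phenol may add back to this acrylate without stereocontrol. The fallback forms the C2–C3 bond with the ether already in place, so that no β-leaving group ever sits next to the acidic α-hydrogen. It sets out from phenol 12 and imide 8. Phenol 12 is alkylated with ClCH2SMe (Cs2CO3, NaI, DMF) to triisopropyl[3-(methylsulfanylmethoxy)phenoxy]silane F3, and SO2Cl2 in CH2Cl2 at 0 °C converts this into [3-(chloromethoxy)phenoxy]triisopropylsilane F4. The trichlorotitanium enolate 9, made from 8 as in step 6, is then alkylated with F4 at 0 °C in the manner of the benzyloxymethyl chloride alkylation of such enolates. The electrophile should enter anti to the benzyl group as formaldehyde does, which gives 13 directly and replaces steps 6 and 8.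

**Further compounds**

F1 | step 10 | (3S,4S)-3-[5-bromo-4-methoxy-2-(triisopropylsilyloxy)phenyl]-7-(triisopropylsilyloxy)-3,4-dihydro-2H-chromen-4-ol | COc1cc(O[Si](C(C)C)(C(C)C)C(C)C)c([C@H]2COc3cc(O[Si](C(C)C)(C(C)C)C(C)C)ccc3[C@H]2O)cc1Br
F2 | step 11 | (3S)-3-[4-methoxy-5-(prop-2-en-1-yl)-2-(triisopropylsilyloxy)phenyl]-7-(triisopropylsilyloxy)-2,3-dihydro-4H-chromen-4-one | COc1cc(O[Si](C(C)C)(C(C)C)C(C)C)c([C@H]2COc3cc(O[Si](C(C)C)(C(C)C)C(C)C)ccc3C2=O)cc1CC=C
F3 | step 8 | triisopropyl[3-(methylsulfanylmethoxy)phenoxy]silane | CSCOc1cccc(O[Si](C(C)C)(C(C)C)C(C)C)c1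
F4 | step 8 | [3-(chloromethoxy)phenoxy]triisopropylsilane | ClCOc1cccc(O[Si](C(C)C)(C(C)C)C(C)C)c1
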